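## Analysis of the target

The target 17 is a depside: two benzene rings joined through an aryl ester, with no stereocentre and no ring other than the two arenes. Ring A is a 2-hydroxy-4-methoxy-6-methylbenzoyl unit whose C1 carbonyl is the acyl half of the ester. Ring B is a benzoic acid with the carboxyl at C1, a free hydroxyl at C2, the ester oxygen at C4 and an n-pentyl chain at C6, so the carboxyl sits between two ortho substituents. The sensitive groups are the aryl ester, which does not survive hydroxide or alkoxide once formed, and the ring B carboxylic acid, a β-resorcylic acid that can lose carbon dioxide under hot or strongly acidic conditions. The difficulty is therefore one of regiochemistry and order, not stereochemistry. The 1,2,3,5 pattern of ring B must be set unambiguously, only O4 of ring B may be acylated, two di-ortho-substituted partners must be joined, and every group still present after esterification must come off without hydrolysis. The plan rests on ring B C6 (pentyl) and C1 (carboxyl) being neighbours, with C1 flanked on its other side by the C2 oxygen and the second oxygen at C4. That is the pattern left when a carbon nucleophile and then carbon dioxide add across the triple bond of 3,5-dimethoxybenzyne 6.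

## Retrosynthetic reasoning

Final deprotection. 17 is traced back to 16, which carries a benzyl ester on the ring B carboxyl and a benzyl ether on ring A O2. No skeletal bond is cut. Both groups fall in one neutral hydrogenolysis, so the aryl ester never meets a hydrolytic reagent.

Depside ester. 16 is cut at the bond between the ring A C1 carbonyl and ring B O4, giving acid chloride 15 and diol ester 10. This is the only bond joining the two aromatic halves, so cutting it makes the route convergent. The forward reaction must acylate O4 and leave O2–H alone. In 10 the O2 hydroxyl is hydrogen-bonded to the benzyl ester carbonyl and shielded by it, while O4–H is the more acidic and exposed phenol. The ring A phenol is masked in 15 so that the acyl donor cannot acylate itself.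

Ring A branch. 15 comes from acid 14, 14 from ester 13, 13 from phenol 12, and 12 from commercial 11. These are functional-group changes only, because the carbon skeleton of ring A is bought. The two hydroxyls of 11 are differentiated by the same hydrogen bond to an ortho ester, so O4 is methylated first and O2 benzylated second.

Ring B protecting-group changes. 10 is the benzyl ester of dihydroxy acid 9, and 9 is the product of cleaving both methyl ethers of 8. Methyl ethers are chosen for the stage before because they survive organolithium reagents and because one of them directs the aryne addition. They are removed early, on a small acid, and not from the finished depside.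

Key disconnection. In 8 the ring B C6–pentyl bond and the C1–carboxyl bond are cut together. This leads through aryllithium 7 to aryne 6, and through ortho-lithiated fluoroarene 5 to the symmetrical arene 3, with 2 as the pentyl source and 4 as the carboxyl source. The cut is made here because both bonds lie on adjacent carbons next to an oxygen, so one operation sets the whole substitution pattern. A stepwise plan would need separate, regiocontrolled introductions of the chain and the carboxyl. The forward step has to lithiate 3 next to fluorine, eliminate to 6, add 2 at the aryne carbon remote from the neighbouring methoxy group, and trap 7 with 4.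

Organolithium. 2 is traced to the primary chloride 1 by reductive metalation, a one-step preparation.

## Alternatives that were turned down

Alternative 1: Ring A is built last by unravelling it at its C1–C6 bond to an open-chain triketo ester already attached to ring B O4, benzyl 2-hydroxy-6-pentyl-4-[(3,5,7-trioxooctanoyl)oxy]benzoate A1. In the forward key step the C2 methylene of the chain adds to the C7 ketone, and dehydration and enolisation give benzyl 4-[(2,4-dihydroxy-6-methylbenzoyl)oxy]-2-hydroxy-6-pentylbenzoate A2.
- For: the route is biomimetic, needs no protecting group on ring A, and forms the ester bond with a flexible acyl donor instead of a 2,6-disubstituted benzoyl chloride. On that last point it is stronger than the chosen route.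
- Against: the chain in A1 hangs on an aryl ester, a good leaving group. The C5 enol oxygen can attack the C1 carbonyl, close a 4-hydroxypyran-2-one and expel the ring B phenoxide, and the base that drives the aldol is the kind of reagent that cleaves depsides.
- Against: A2 still needs selective methylation of ring A O4 on the complete depside, and ring B must still be made by some other route.
- Comparison: the alternative adds a ring construction for a ring that is commercial as 11, so it gains nothing in step count. The chosen route offers in its place a purchased ring A and an acylation whose selectivity follows from the hydrogen bond in 10.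

Alternative 2: Ring B is cut at C1–C2 and C5–C6 into 1,1-dimethoxy-3-(trimethylsilyloxy)buta-1,3-diene A3 and benzyl oct-2-ynoate A4. The forward key step is a Diels–Alder addition across the triple bond followed by loss of methanol, giving benzyl 4-hydroxy-2-methoxy-6-pentylbenzoate A5.
- For: polarity matching sets the regiochemistry, since the nucleophilic methylene terminus of A3 bonds to the pentyl-bearing β-carbon of A4.
- For: A5 has O4 free and O2 capped, and the benzyl ester is in place from the start. This differentiates the ring B oxygens more explicitly than the chosen route does, and the decarboxylation-prone acid 9 is never handled. On both points the alternative is stronger.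
- Against: a β-alkyl ynoate with one activating group is a slow dienophile, and the ketene-acetal diene A3 must be prepared and is labile to heat and moisture.
- Against: the O2 methyl of ring B would have to be removed at the very end, on the whole depside, beside an aryl ester and a ring A methyl ether that must stay. A chelation-controlled Lewis-acid cleavage might single it out, but that places the most delicate deprotection on the most valuable compound.
- Comparison: step counts are similar. The chosen route cleaves its methyl ethers early on the simple acid 8, relies on the inherent difference between O2–H and O4–H in 10, and ends with a hydrogenolysis only.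

Alternative 3: Ring A is cut at C1–C2 and C5–C6. The dienophile is a but-2-ynoate already esterified to ring B O4, benzyl 2-(benzyloxy)-4-(but-2-ynoyloxy)-6-pentylbenzoate A6, and the diene is 1,3-dimethoxy-1-(trimethylsilyloxy)buta-1,3-diene A7. Cycloaddition and loss of methanol would give benzyl 2-(benzyloxy)-4-[(2-hydroxy-4-methoxy-6-methylbenzoyl)oxy]-6-pentylbenzoate A8.
- For: A8 has the ring A pattern complete, the ester bond is formed with a small unhindered acid, and only a hydrogenolysis remains. It equals the chosen route on the end game and is stronger on avoiding a hindered acylation.
- Against: A6 is an aryl ynoate, an activated ester, exposed to a strongly nucleophilic silyl ketene acetal. Acyl transfer or conjugate addition without ring closure compete, and the β-methyl ynoate is a poor dienophile.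
- Against: ring B must carry a benzyl ether on O2 with O4 free, the reverse of the natural reactivity of 10, which costs a protect, benzylate, deprotect sequence.
- Against: ring A is made from scratch although 11 supplies it after one methylation, and ring B is still unmade.
- Comparison: the alternative is weaker on step economy and puts an uncertain cycloaddition late, on the finished ring B. The chosen route places its one demanding step at the start, on inexpensive materials.

Key step: step 2

Remark on the chemistry: locants on ring B follow the benzoic acid (C1 is the carbon bearing the carboxyl), and locants on ring A follow its benzoyl carbon as C1. Compound 2 is handled as a titrated hexane solution and 15 is carried on crude.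

## Route

Step 1
Reactants: 1 1-chloropentane
Product: 2 pentyllithium
Conditions: Li (dispersion, 1% Na, 2.2 equiv), hexane, reflux, Ar; filter; titrate
Reagents that add atoms: lithium, [Li]
Why: Reductive lithiation of a primary alkyl chloride by lithium metal in a hydrocarbon is the standard preparation of n-alkyllithiums; the chloride keeps Wurtz coupling low and the LiCl formed is insoluble and is filtered off.

Step 2
Reactants: 3 1-fluoro-3,5-dimethoxybenzene; 2 pentyllithium; 4 carbon dioxide
Product: 8 2,4-dimethoxy-6-pentylbenzoic acid, via (2-fluoro-4,6-dimethoxyphenyl)lithium 5 (not isolated), via 3,5-dimethoxybenzyne 6 (not isolated), via (2,4-dimethoxy-6-pentylphenyl)lithium 7 (not isolated)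
Conditions: 2 (2.4 equiv, hexane), THF, −78 °C → 0 °C; then 4 (dry gas), −78 °C → rt; 2 M HCl
Reagents that add atoms: none
Why: This is a directed ortho-lithiation, aryne formation, carbolithiation and carboxylation in one flask. The first equivalent of 2 removes the proton at C2 of 3, the most acidic site because fluorine and a methoxy group flank it, giving 5, and on warming 5 loses lithium fluoride to give aryne 6. A second equivalent of 2 adds to the aryne carbon remote from the neighbouring methoxy group, because the inductive pull of that oxygen stabilises negative charge on the adjacent carbon and the oxygen can coordinate lithium there, so 7 carries lithium between the pentyl and methoxy groups. Carbon dioxide 4 then carboxylates that carbon, which places pentyl, carboxyl and methoxy on three consecutive ring carbons with the second methoxy para to the pentyl-bearing position's neighbour, as in 8. The closest known reaction type is generation of a 3-alkoxyaryne from a fluoroarene with an alkyllithium, regioselective addition of a second alkyllithium and electrophilic trapping of the ortho-alkoxy aryllithium. No ring is closed and no stereocentre is formed. Two selectivities are needed: the lithiation site, secured by fluorine as the strongest acidifying group (lithiation between the two methoxy groups has no leaving group beside it and cannot give an aryne), and the sense of addition to 6, secured by the methoxy group next to the triple bond. Adding 3 to an excess of 2 keeps the alkyllithium concentration high so that 2, not 5 or 7, captures the aryne.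

Step 3
Reactants: 8 2,4-dimethoxy-6-pentylbenzoic acid
Product: 9 2,4-dihydroxy-6-pentylbenzoic acid
Conditions: BBr3 (4 equiv, 1 M in CH2Cl2), CH2Cl2, −78 °C → rt; pour onto ice, extract cold
Reagents that add atoms: none
Why: Lewis-acid cleavage of aryl methyl ethers; the O2 methyl goes first through a boron chelate with the carboxyl and the O4 methyl follows at room temperature, and without heating the β-resorcylic acid should keep its carboxyl group.

Step 4
Reactants: 9 2,4-dihydroxy-6-pentylbenzoic acid
Product: 10 benzyl 2,4-dihydroxy-6-pentylbenzoate
Conditions: BnBr (1.05 equiv), KHCO3 (1.1 equiv), DMF, rt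
Reagents that add atoms: benzyl bromide, BrCc1ccccc1
Why: Hydrogencarbonate ionises only the carboxylic acid, so SN2 alkylation takes place at the carboxylate and the two phenols, which stay protonated, are left free.

Step 5
Reactants: 11 methyl orsellinate (methyl 2,4-dihydroxy-6-methylbenzoate)
Product: 12 methyl 2-hydroxy-4-methoxy-6-methylbenzoate
Conditions: MeI (1.1 equiv), K2CO3 (1.1 equiv), acetone, rt → 40 °C
Reagents that add atoms: iodomethane, CI
Why: Williamson etherification; O4–H is the more acidic and unhindered phenol, while O2–H is held in a hydrogen bond to the ester carbonyl and reacts far more slowly, so one equivalent of iodomethane should methylate O4 only.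

Step 6
Reactants: 12 methyl 2-hydroxy-4-methoxy-6-methylbenzoate
Product: 13 methyl 2-(benzyloxy)-4-methoxy-6-methylbenzoate
Conditions: BnBr (1.5 equiv), K2CO3 (2 equiv), DMF, 70 °C
Reagents that add atoms: benzyl bromide, BrCc1ccccc1
Why: Williamson etherification of the chelated phenol under more forcing conditions (polar aprotic solvent, heat, excess halide); no other nucleophilic site remains.

Step 7
Reactants: 13 methyl 2-(benzyloxy)-4-methoxy-6-methylbenzoate
Product: 14 2-(benzyloxy)-4-methoxy-6-methylbenzoic acid
Conditions: KOH (10 equiv), DMSO–H2O (4:1), 100 °C; then cold 1 M HCl
Reagents that add atoms: potassium hydroxide, [K+].[OH-]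
Why: Saponification of a di-ortho-substituted benzoate; poorly solvated hydroxide in aqueous DMSO is reactive enough to attack the hindered carbonyl, and the benzyl and methyl ethers are inert to base.

Step 8
Reactants: 14 2-(benzyloxy)-4-methoxy-6-methylbenzoic acid
Product: 15 2-(benzyloxy)-4-methoxy-6-methylbenzoyl chloride
Conditions: (COCl)2 (1.5 equiv), DMF (cat.), CH2Cl2, 0 °C → rt; evaporate, use at once
Reagents that add atoms: oxalyl chloride, ClC(=O)C(=O)Cl
Why: Acid chloride formation through the chloroiminium species formed from DMF and oxalyl chloride; the conditions are mild and leave only volatile co-products, and the benzyl ether should tolerate them at room temperature.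

Step 9
Reactants: 15 2-(benzyloxy)-4-methoxy-6-methylbenzoyl chloride; 10 benzyl 2,4-dihydroxy-6-pentylbenzoate
Product: 16 benzyl 4-{[2-(benzyloxy)-4-methoxy-6-methylbenzoyl]oxy}-2-hydroxy-6-pentylbenzoate
Conditions: Et3N (1.3 equiv), DMAP (0.1 equiv), CH2Cl2, 0 °C → rt
Reagents that add atoms: none
Why: DMAP-catalysed acylation of a phenol by an acid chloride; O4–H of 10 is the more acidic and accessible hydroxyl, whereas O2–H is hydrogen-bonded to the benzyl ester and flanked by it, so one equivalent of the hindered acyl donor should react at O4 only.

Step 10
Reactants: 16 benzyl 4-{[2-(benzyloxy)-4-methoxy-6-methylbenzoyl]oxy}-2-hydroxy-6-pentylbenzoate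
Product: 17 2-hydroxy-4-[(2-hydroxy-4-methoxy-6-methylbenzoyl)oxy]-6-pentylbenzoic acid
Conditions: H2 (1 atm), 10% Pd/C, EtOAc, rt
Reagents that add atoms: none
Why: Catalytic hydrogenolysis cleaves the benzyl ester and the benzyl aryl ether under neutral conditions; the aryl ester, the methyl ether and both arenes are untouched, and the acid is released without heat or strong acid.

## Compound list

1 | 1-chloropentane | CCCCCCl | starting material
2 | pentyllithium | [Li]CCCCC | intermediate
3 | 1-fluoro-3,5-dimethoxybenzene | COc1cc(F)cc(OC)c1 | starting material
4 | carbon dioxide | O=C=O | starting material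
5 | (2-fluoro-4,6-dimethoxyphenyl)lithium | [Li]c1c(F)cc(OC)cc1OC | intermediate
6 | 3,5-dimethoxybenzyne (1,2-didehydro-3,5-dimethoxybenzene) | COC1=CC(OC)=CC#C1 | intermediate
7 | (2,4-dimethoxy-6-pentylphenyl)lithium | [Li]c1c(CCCCC)cc(OC)cc1OC | intermediate
8 | 2,4-dimethoxy-6-pentylbenzoic acid | CCCCCc1cc(OC)cc(OC)c1C(=O)O | intermediate
9 | 2,4-dihydroxy-6-pentylbenzoic acid | CCCCCc1cc(O)cc(O)c1C(=O)O | intermediate
10 | benzyl 2,4-dihydroxy-6-pentylbenzoate | CCCCCc1cc(O)cc(O)c1C(=O)OCc1ccccc1 | intermediate
11 | methyl orsellinate (methyl 2,4-dihydroxy-6-methylbenzoate) | COC(=O)c1c(C)cc(O)cc1O | starting material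
12 | methyl 2-hydroxy-4-methoxy-6-methylbenzoate | COC(=O)c1c(C)cc(OC)cc1O | intermediate
13 | methyl 2-(benzyloxy)-4-methoxy-6-methylbenzoate | COC(=O)c1c(C)cc(OC)cc1OCc1ccccc1 | intermediate
14 | 2-(benzyloxy)-4-methoxy-6-methylbenzoic acid | OC(=O)c1c(C)cc(OC)cc1OCc1ccccc1 | intermediate
15 | 2-(benzyloxy)-4-methoxy-6-methylbenzoyl chloride | ClC(=O)c1c(C)cc(OC)cc1OCc1ccccc1 | intermediate
16 | benzyl 4-{[2-(benzyloxy)-4-methoxy-6-methylbenzoyl]oxy}-2-hydroxy-6-pentylbenzoate | CCCCCc1cc(OC(=O)c2c(C)cc(OC)cc2OCc2ccccc2)cc(O)c1C(=O)OCc1ccccc1 | intermediate
17 | 2-hydroxy-4-[(2-hydroxy-4-methoxy-6-methylbenzoyl)oxy]-6-pentylbenzoic acid | CCCCCc1cc(OC(=O)c2c(C)cc(OC)cc2O)cc(O)c1C(=O)O | target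

## Step count and least certain steps

Total step count: 10. Longest linear sequence: 6 steps (steps 1, 2, 3, 4, 9, 10 on the ring B side; steps 5 to 10 on the ring A side are equally long).

Step 2 (key step). Several processes can erode it.
- Lithiation between the two methoxy groups of 3 gives a species that cannot eliminate and wastes substrate and base.
- If the concentration of 2 falls, aryllithium 5 or 7 can add to the aryne in place of 2, which leads to biaryl formation.
- 7 can be protonated by solvent before the carboxylation if the mixture is kept warm too long.
- Surplus 2 is carboxylated as well, and the aliphatic acid formed has to be separated from 8; addition of organolithium to the lithium carboxylate is a further loss.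

Fallback: set out from 3 and 2 and run the same aryne carbolithiation, but quench with a proton source to obtain 1,3-dimethoxy-5-pentylbenzene F1; any unproductively lithiated substrate then simply returns as 3. The carboxyl carbon is introduced by electrophilic substitution instead of carbanion trapping. Vilsmeier–Haack formylation (POCl3, DMF) attacks the position para to one methoxy group and ortho to the other and should give 2,4-dimethoxy-6-pentylbenzaldehyde F2. Pinnick oxidation (NaClO2, NaH2PO4, 2-methylbut-2-ene, aqueous tert-butanol) converts F2 into 8, where the route is rejoined.

Step 3. The likely failure is loss of carbon dioxide from the electron-rich acid by ipso-protonation while the ethers are cleaved or during the acidic quench. Incomplete cleavage of the non-chelated O4 methyl is the second risk. Fallback: set out from 8 and accept the decarboxylation deliberately. Hot HBr in acetic acid cleaves both ethers and removes the carboxyl to give 5-pentylbenzene-1,3-diol F3. The carboxyl is then put back by chelation-directed carboxylation with methyl magnesium carbonate (MeOMgOCO2Me) in DMF at about 120 °C, a Kolbe–Schmitt-type reaction that is an established entry to 9. The route is rejoined at 9.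

Step 9. Both partners are hindered, so acylation may be slow, and a slow reaction gives time for hydrolysis of 15 or for acylation at O2 as well as O4. Fallback: set out from 12 and 10 and avoid both the protected acid and the acid chloride. Saponify 12 (KOH, aqueous DMSO, heat, cold acidification) to 2-hydroxy-4-methoxy-6-methylbenzoic acid F4. Condense F4 directly with 10 through the mixed anhydride formed with trifluoroacetic anhydride in toluene at room temperature; the chelated ortho hydroxyl of F4 does not compete as a nucleophile. This gives benzyl 2-hydroxy-4-[(2-hydroxy-4-methoxy-6-methylbenzoyl)oxy]-6-pentylbenzoate F5. Hydrogenolysis of F5 (H2, 10% Pd/C, EtOAc) removes the single benzyl group and rejoins the route at 17.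

Step 7. Hydroxide attack at the di-ortho-substituted ester carbonyl may be too slow, and prolonged heating in strong base risks incomplete conversion or erosion of the benzyl ether. Fallback: set out from 13 and change the oxidation-state path so that no tetrahedral intermediate with a bulky nucleophile is needed. Reduce 13 with LiAlH4 in THF to [2-(benzyloxy)-4-methoxy-6-methylphenyl]methanol F6. Oxidise F6 with MnO2 in CH2Cl2 to 2-(benzyloxy)-4-methoxy-6-methylbenzaldehyde F7. Pinnick oxidation (NaClO2, NaH2PO4, 2-methylbut-2-ene) of F7 gives 14, where the route is rejoined.

## Further compounds

F1 | step 2 | 1,3-dimethoxy-5-pentylbenzene | CCCCCc1cc(OC)cc(OC)c1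
F2 | step 2 | 2,4-dimethoxy-6-pentylbenzaldehyde | CCCCCc1cc(OC)cc(OC)c1C=O
F3 | step 3 | 5-pentylbenzene-1,3-diol | CCCCCc1cc(O)cc(O)c1
F4 | step 9 | 2-hydroxy-4-methoxy-6-methylbenzoic acid | OC(=O)c1c(C)cc(OC)cc1O
F5 | step 9 | benzyl 2-hydroxy-4-[(2-hydroxy-4-methoxy-6-methylbenzoyl)oxy]-6-pentylbenzoate | CCCCCc1cc(OC(=O)c2c(C)cc(OC)cc2O)cc(O)c1C(=O)OCc1ccccc1
F6 | step 7 | [2-(benzyloxy)-4-methoxy-6-methylphenyl]methanol | OCc1c(C)cc(OC)cc1OCc1ccccc1
F7 | step 7 | 2-(benzyloxy)-4-methoxy-6-methylbenzaldehyde | O=Cc1c(C)cc(OC)cc1OCc1ccccc1
A1 | alternative 1 | benzyl 2-hydroxy-6-pentyl-4-[(3,5,7-trioxooctanoyl)oxy]benzoate | CCCCCc1cc(OC(=O)CC(=O)CC(=O)CC(C)=O)cc(O)c1C(=O)OCc1ccccc1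
A2 | alternative 1 | benzyl 4-[(2,4-dihydroxy-6-methylbenzoyl)oxy]-2-hydroxy-6-pentylbenzoate | CCCCCc1cc(OC(=O)c2c(C)cc(O)cc2O)cc(O)c1C(=O)OCc1ccccc1
A3 | alternative 2 | 1,1-dimethoxy-3-(trimethylsilyloxy)buta-1,3-diene | COC(OC)=CC(=C)O[Si](C)(C)C
A4 | alternative 2 | benzyl oct-2-ynoate | CCCCCC#CC(=O)OCc1ccccc1
A5 | alternative 2 | benzyl 4-hydroxy-2-methoxy-6-pentylbenzoate | CCCCCc1cc(O)cc(OC)c1C(=O)OCc1ccccc1
A6 | alternative 3 | benzyl 2-(benzyloxy)-4-(but-2-ynoyloxy)-6-pentylbenzoate | CCCCCc1cc(OC(=O)C#CC)cc(OCc2ccccc2)c1C(=O)OCc1ccccc1
A7 | alternative 3 | 1,3-dimethoxy-1-(trimethylsilyloxy)buta-1,3-diene | COC(=C)C=C(OC)O[Si](C)(C)C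
A8 | alternative 3 | benzyl 2-(benzyloxy)-4-[(2-hydroxy-4-methoxy-6-methylbenzoyl)oxy]-6-pentylbenzoate | CCCCCc1cc(OC(=O)c2c(C)cc(OC)cc2O)cc(OCc2ccccc2)c1C(=O)OCc1ccccc1
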